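I nearly took the first minutes of the winter run for its rate, and that is a trap while the rate per free monomer is still moving.

| flask | free monomer | initiator | remark | time |
|---|---|---|---|---|
| winter | 0.10 M | 0.75 mM | run made earlier |  |
| west | 0.10 M | 0.50 mM |  | 30 min |
| south-west | 0.40 M | 0.50 mM |  | 30 min |

winter run (percent of the free monomer charged)

| time / min | monomer in chains / % |
|---|---|
| 1.33 | 4.7 |
| 2.50 | 11.8 |
| 4.00 | 22.1 |
| 6.00 | 36.0 |
| 10.0 | 55.7 |
| 20.0 | 85.6 |

(readings scatter by 0.5 percentage points)

- the average divides the monomer in chains by the number of chains begun, living and dead together
- the earlier runs do not show the number of chains; that part of a forecast is a guess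
- no earlier run changes the charge of initiator; that part of a forecast is a guess

1. which of the two ends with the longer chains by the average number of monomer units in a chain (chains begun, living or dead) ("neither" if they lie within 10%) (west / south-west / neither)
2. average number of monomer units in a chain (chains begun, living or dead) at the end, west
3. average number of monomer units in a chain (chains begun, living or dead) at the end, south-west

The winter run looked odd to me: it took up 0.0353 min⁻¹ of the charge up to its first reading and still 0.0299 min⁻¹ between its last two, although over that stretch c(free monomer) read only 44.3% and then 14.4% of the charge. Dividing by what was there cleared this up: the slope of ln(c0/c) was 0.0362 min⁻¹ at first and 0.112 min⁻¹ late, so free monomer was taken up faster per unit present late than early, which I read as growing chains rising in number and then standing, with a pseudo-first-order fall after that. Run back to zero, the late line of the winter run meets the time axis at 2.75 min, and this lag, the time at which the late straight line starts, is what I carried.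

Guessing the slope proportional to the initiator charge and the lag unchanged, I reckoned for west a slope of 0.0749 min⁻¹ and 13.0% of free monomer left at 30 min. The number of chains is not shown, so any length is a guess. The forecast said south-west, with 720 for south-west and 177 for west, where it wrote “nearly all initiator used”.

The flasks gave south-west, with 1140 for west and 1980 for south-west.

    free monomer + living end → monomer in chains + living end, rate k1*[living end]*[free monomer] (k = 19.0 L mol⁻¹ s⁻¹)
    free monomer + initiator → living end + monomer in chains (k = 0.0160 L mol⁻¹ s⁻¹)
    2 initiator → spent initiator B (k = 15.0 L mol⁻¹ s⁻¹)
    initiator → spent initiator A (k = 0.00170 s⁻¹)

In west at 30 min the living end stood at 8.08 × 10⁻⁵ M, which is 16.2% of the initiator charge. The slope of ln(c0/c) in west from 15.0 min to 30.0 min was 0.0918 min⁻¹, not my 0.0749 min⁻¹. Run back to zero, this line of west meets the time axis at 2.54 min, against the lag of 2.75 min read from the winter run. The winter lag with this slope gives 42.8% of free monomer for west read at 12 min, and that flask held 41.8%.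

Readings and results are calculated with constants of no real substance.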